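**Retrosynthetic overview**

1. Target 37 ⇐ enaminone 36 (base hydrolysis, desilylation) ⇐ isoxazole 35 ⇐ isoxazoline 34 ⇐ enone 28 + aryl nitrile oxide 33; one cycloaddition brings the aroyl carbon to C3 and the oxygen to C2.
2. 28 ⇐ silyl enol ether ynone 27 by gold-catalysed 6-endo-dig closure of ring B (C1–C2–C3–C4–C5–C9) at C1–C2. The strategy rests on this bond: it joins the prenylated bridgehead C1, which lies beside quaternary C8 of ring A (C1–C9–C5–C6–C7–C8), to the carbonyl-level carbon C2, and is made from the propynoyl arm held on the less hindered bridgehead C5.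
3. 27 ⇐ ring A ketone 14: C5 is prenylated, then made quaternary by an axial aldol with a silylated propynal while C1 is still CH2; C1 is prenylated afterwards; C8 comes from anti cuprate addition to enone 10.
4. 10 ⇐ (S)-enone 8 ⇐ aldehyde 5 + methyl vinyl ketone by enamine-catalysed Michael addition and aldol closure (sets C7).
5. Ring order: ring A (step 2), ring B (step 13); the isoxazole ring (steps 17–19) is temporary.

Key step: step 13

**Remarks and assumptions**

- The bicyclo[3.3.1]nonane numbering of the target is used for all intermediates: C1 and C5 are the prenylated bridgeheads, C9 the bridging ketone, C2–C3–C4 the aroyl-dione bridge, C7 carries geranyl, C8 carries methyl and homoprenyl. Geranyl = (2E)-3,7-dimethylocta-2,6-dienyl, prenyl = 3-methylbut-2-enyl, homoprenyl = 4-methylpent-3-enyl.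
- Assumption: the (S)-prolinol ether of step 2 follows the usual enamine face-shielding model. The target is drawn as one enol tautomer of the 3-aroyl-2,4-dione.
- Remark on the order at C5 and C1: C5 is made quaternary before C1 carries its prenyl group. An axial substituent on C1 would sit 1,3 to the electrophile arriving at C5, and the facial outcome would then depend on an uncontrolled C1 epimer.

**Route**

Step 1
Reactants: 1 geranyl bromide; 2 N-tert-butylethanimine
Product: 5 (4E)-5,9-dimethyldeca-4,8-dienal, via lithiated tert-butylimine 3 (not isolated), via alkylated tert-butylimine 4 (not isolated)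
Conditions: LiN(i-Pr)2, THF, 0 °C; 1, −78 → 0 °C; aq. oxalic acid, rt
Reagents that add atoms: water, O
Why: Aza-enolate alkylation of a metalated aldimine; the soft carbanion displaces the primary allylic bromide directly, so the E-alkene is kept, and mild aqueous acid hydrolyses the imine to the aldehyde.

Step 2
Reactants: 5 (4E)-5,9-dimethyldeca-4,8-dienal; 6 methyl vinyl ketone
Product: 8 (S)-4-geranylcyclohex-2-en-1-one, via (S)-2-geranyl-5-oxohexanal 7 (not isolated)
Conditions: (S)-2-[methoxy(diphenyl)methyl]pyrrolidine (5 mol %), ethyl 3,4-dihydroxybenzoate (20 mol %), neat, 4 °C; then LiOH, i-PrOH, rt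
Reagents that add atoms: none
Why: Enamine-catalysed asymmetric Michael addition followed by intramolecular aldol condensation; the diphenyl(methoxy)methyl group of the (S)-catalyst blocks one face of the E-enamine so that C7 should form as S, and closure of ring A to the enone should be faster than epimerisation of the α-branched aldehyde.

Step 3
Reactants: 8 (S)-4-geranylcyclohex-2-en-1-one
Product: 9 trimethylsilyl enol ether (C9=C1) of trans-4-geranyl-3-methylcyclohexanone, (3S,4S)
Conditions: Me2CuLi, Me3SiCl, Et2O–THF, −78 °C; Et3N, pentane work-up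
Reagents that add atoms: lithium dimethylcuprate, [Li+].C[Cu-]C; chlorotrimethylsilane, C[Si](C)(C)Cl
Why: Conjugate addition of a Gilman cuprate with in situ silyl trapping; methyl enters anti to the C7 geranyl group (this C8 centre is erased in step 4) and the enolate is fixed regiospecifically.

Step 4
Reactants: 9 trimethylsilyl enol ether
Product: 10 (S)-4-geranyl-3-methylcyclohex-2-en-1-one
Conditions: Pd(OAc)2 (1.05 equiv), MeCN, rt
Reagents that add atoms: none
Why: Saegusa–Ito oxidation; the divalent palladium enolate at C1 loses the C8 hydride by syn β-elimination and gives back the enone, now with the C8 methyl in place and C7 untouched.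

Step 5
Reactants: 10 (S)-4-geranyl-3-methylcyclohex-2-en-1-one; 11 5-bromo-2-methylpent-2-ene
Product: 14 (3R,4S)-4-geranyl-3-methyl-3-homoprenylcyclohexan-1-one (homoprenyl trans to geranyl), via (4-methylpent-3-enyl)magnesium bromide 12 (not isolated), via trimethylsilyl enol ether 13 (not isolated)
Conditions: 11, Mg, THF; add to 10, CuBr·SMe2 (10 mol %), Me3SiCl, DMPU, THF, −78 → −40 °C; then 1 M HCl, 0 °C
Reagents that add atoms: none
Why: Copper-catalysed conjugate addition of a Grignard reagent promoted by Me3SiCl; the C7 geranyl group sits pseudoaxial to avoid allylic strain with the C8 methyl and the nucleophile enters anti to it, which sets quaternary C8 with homoprenyl trans and methyl cis to geranyl, and the acid work-up frees the ketone.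

Step 6
Reactants: 14 ring A ketone; 15 prenyl bromide
Product: 17 C5-prenyl ketone (6-prenyl derivative of 14; C5 epimers), via kinetic lithium enolate 16 (not isolated)
Conditions: LiN(i-Pr)2, THF, −78 °C; 15, DMPU, −78 → −20 °C
Reagents that add atoms: none
Why: Kinetic enolate alkylation; the amide base takes a proton from the open C5 methylene and not from the C1 methylene beside quaternary C8, and the C5 configuration does not matter because this hydrogen is removed in step 7.

Step 7
Reactants: 17 C5-prenyl ketone
Product: 18 tetrasubstituted trimethylsilyl enol ether (C9=C5)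
Conditions: Me3SiCl, NaI, Et3N, MeCN, 40 °C
Reagents that add atoms: chlorotrimethylsilane, C[Si](C)(C)Cl
Why: Silyl enol ether formation under equilibrating conditions; the tetrasubstituted C9=C5 isomer should be favoured over the C9=C1 isomer, which would place the double bond beside quaternary C8.

Step 8
Reactants: 18 trimethylsilyl enol ether; 19 3-(trimethylsilyl)propynal
Product: 22 ring A ketone in which quaternary C5 carries prenyl (cis to geranyl) and CH(OSiEt3)C≡CSiMe3 (trans to geranyl; carbinol epimers), via lithium enolate 20 (not isolated), via lithium aldolate 21 (not isolated)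
Conditions: MeLi, THF, 0 °C; 19, −78 °C; Et3SiOTf, −78 → −40 °C
Reagents that add atoms: triethylsilyl trifluoromethanesulfonate, CC[Si](CC)(CC)OS(=O)(=O)C(F)(F)F
Why: Regiospecific lithium enolate generation from the silyl enol ether with MeLi, then aldol addition; with C1 still a methylene the only bias is the C7 geranyl group, so the aldehyde adds axially on the face trans to it and sets quaternary C5 with prenyl cis to geranyl, and silylation of the cold aldolate blocks retro-aldol cleavage.

Step 9
Reactants: 22 silyl-protected aldol; 15 prenyl bromide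
Product: 24 C1-prenyl derivative of 22 (C1 epimers), via lithium enolate 23 (not isolated)
Conditions: LiN(i-Pr)2, THF, −78 → 0 °C; 15, DMPU, −40 → 0 °C
Reagents that add atoms: none
Why: Enolate alkylation at the only enolisable position left (C5 is quaternary); C-prenylation gives the C1-prenyl ketone as an epimer mixture that converges in step 12.

Step 10
Reactants: 24 C1-prenyl ketone
Product: 25 β-hydroxy ketone with C5 carrying prenyl and CH(OH)C≡CH
Conditions: Bu4NF, AcOH, THF, 0 °C → rt
Reagents that add atoms: none
Why: Fluoride-mediated desilylation buffered with acetic acid removes the O-triethylsilyl and C-trimethylsilyl groups together, and the buffer suppresses retro-aldol cleavage.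

Step 11
Reactants: 25 β-hydroxy ketone
Product: 26 2,6-diprenyl-6-propynoyl ring A ketone (C1 epimers)
Conditions: Dess–Martin periodinane, NaHCO3, CH2Cl2, 0 °C → rt
Reagents that add atoms: none
Why: Dess–Martin oxidation of the propargylic alcohol under buffered conditions gives the terminal ynone; C5 bears no hydrogen, so the 1,3-diketone cannot enolise or epimerise there.

Step 12
Reactants: 26 ynone diketone
Product: 27 C9 tert-butyldimethylsilyl enol ether (C9=C1) of 26
Conditions: t-BuMe2SiOTf, 2,6-di-tert-butyl-4-methylpyridine, CH2Cl2, 0 °C → rt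
Reagents that add atoms: tert-butyldimethylsilyl trifluoromethanesulfonate, CC(C)(C)[Si](C)(C)OS(=O)(=O)C(F)(F)F
Why: Soft enolisation (silyl triflate activation of the C9 ketone, deprotonation by a hindered pyridine); only C1–H is available, so the tetrasubstituted C9=C1 silyl enol ether forms regiospecifically, and the non-nucleophilic base cannot add to the ynone.

Step 13
Reactants: 27 silyl enol ether ynone
Product: 28 1,5-diprenyl-7-geranyl-8-methyl-8-homoprenylbicyclo[3.3.1]non-2-ene-4,9-dione
Conditions: [(t-Bu)2(2-biphenylyl)P]Au(NCMe)SbF6 (5 mol %), acetone (undried), rt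
Reagents that add atoms: none
Why: The cationic monovalent gold complex binds the terminal alkyne of the ynone, the tetrasubstituted silyl enol ether carbon C1 adds to the alkyne terminus C2 anti to gold, the silyl group passes to water and the C3 vinyl-gold is protonated, which gives the C9 ketone and the C2=C3–C4=O enone (gold-catalysed enol ether–alkyne carbocyclisation, a Conia-ene-type reaction). Ring B closes in the 6-endo-dig mode; attack at C3 (5-exo) is disfavoured because conjugation with C4=O makes C2 the electrophilic carbon, and the bulky biaryl phosphine also favours the endo path. The only new stereocentre, C1, is controlled by C5: the propynoyl arm is axial on ring A and can reach only the face of C1 on its own side, anti to the axial C8 methyl, so that C1–C2 and C5–C4 end cis-diaxial on a chair ring A with the C7 geranyl group equatorial. The step needs the enol ether, not the C5 prenyl alkene (a 1,6-enyne partner), to capture the activated alkyne; the far higher nucleophilicity of the silyl enol ether and its fixed distance to C2 should secure this. Intramolecular delivery is what allows quaternary C1 to form beside quaternary C8.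

Step 14
Reactants: 29 3-hydroxybenzaldehyde
Product: 30 3-(tert-butyldimethylsilyloxy)benzaldehyde
Conditions: t-BuMe2SiCl, imidazole, DMF, rt
Reagents that add atoms: tert-butyldimethylsilyl chloride, CC(C)(C)[Si](C)(C)Cl
Why: Silylation of the phenol with a silyl chloride and imidazole protects it against ring chlorination in step 16 and against O-addition to the nitrile oxide.

Step 15
Reactants: 30 silylated aldehyde
Product: 31 (E)-3-(tert-butyldimethylsilyloxy)benzaldehyde oxime
Conditions: NH2OH·HCl, NaOAc, EtOH–H2O, rt
Reagents that add atoms: hydroxylamine hydrochloride, NO.Cl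
Why: Oxime formation by condensation of the aldehyde with hydroxylamine.

Step 16
Reactants: 31 oxime
Product: 32 N-hydroxy-3-(tert-butyldimethylsilyloxy)benzimidoyl chloride
Conditions: N-chlorosuccinimide, DMF, rt
Reagents that add atoms: N-chlorosuccinimide, O=C1CCC(=O)N1Cl
Why: Chlorination of the aldoxime C–H gives the hydroximoyl chloride, a storable nitrile oxide precursor.

Step 17
Reactants: 28 bicyclic enone; 32 hydroximoyl chloride
Product: 34 cis-fused isoxazoline across C2–C3 (ring oxygen on C2; aryl-bearing carbon on C3), via 3-(tert-butyldimethylsilyloxy)benzonitrile oxide 33 (not isolated)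
Conditions: 32 (3 equiv), Et3N (slow addition, 12 h), CH2Cl2, rt
Reagents that add atoms: none
Why: 1,3-Dipolar (Huisgen) cycloaddition of the nitrile oxide released by slow dehydrochlorination; the dipole oxygen should bond to the β-carbon C2 and the nitrile carbon to the α-carbon C3 (the usual orientation for cyclic enones, reinforced because the aryl-bearing end avoids neopentyl C2), addition is cis on the face away from the C6–C7–C8 bridge, both new centres are erased in step 18, and the trisubstituted side-chain alkenes are far poorer dipolarophiles than the conjugated cis-alkene.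

Step 18
Reactants: 34 isoxazoline
Product: 35 isoxazole fused at C2–C3 (3-aryl; C4 ketone on the isoxazole 4-position)
Conditions: activated MnO2, toluene, 80 °C
Reagents that add atoms: none
Why: Dehydrogenation of the 2-isoxazoline to the aromatic isoxazole, made easy by the doubly activated C3–H between the C4 ketone and the C=N bond.

Step 19
Reactants: 35 isoxazole
Product: 37 target CNP0285073.1, via enaminone 36 (not isolated)
Conditions: Mo(CO)6, MeCN–H2O, 80 °C; then aq. LiOH, dioxane, 80 °C; 1 M HCl to pH 3
Reagents that add atoms: water, O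
Why: Reductive N–O cleavage of the isoxazole by zerovalent molybdenum gives the enaminone, and base hydrolysis of this vinylogous amide (addition–elimination with loss of ammonia) releases the 3-aroyl-2,4-dione as its stabilised enolate while hydroxide also cleaves the aryl silyl ether; the basic medium avoids acid-induced cyclisation of prenyl groups onto the enol.

**Compound list**

1 | geranyl bromide | CC(C)=CCC/C(C)=C/CBr | starting material
2 | N-tert-butylethanimine | CC=NC(C)(C)C | starting material
3 | lithiated N-tert-butylethanimine (aza-enolate) | [Li]CC=NC(C)(C)C | intermediate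
4 | N-tert-butyl imine of (4E)-5,9-dimethyldeca-4,8-dienal | CC(C)=CCC/C(C)=C/CCC=NC(C)(C)C | intermediate
5 | (4E)-5,9-dimethyldeca-4,8-dienal | CC(C)=CCC/C(C)=C/CCC=O | intermediate
6 | methyl vinyl ketone | CC(=O)C=C | starting material
7 | (S)-2-geranyl-5-oxohexanal | CC(C)=CCC/C(C)=C/C[C@@H](C=O)CCC(C)=O | intermediate
8 | (S)-4-geranylcyclohex-2-en-1-one | CC(C)=CCC/C(C)=C/C[C@@H]1CCC(=O)C=C1 | intermediate
9 | trimethyl{[(3S,4S)-4-geranyl-3-methylcyclohex-1-en-1-yl]oxy}silane (methyl trans to geranyl) | CC(C)=CCC/C(C)=C/C[C@@H]1CCC(O[Si](C)(C)C)=C[C@H]1C | intermediate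
10 | (S)-4-geranyl-3-methylcyclohex-2-en-1-one | CC(C)=CCC/C(C)=C/C[C@@H]1CCC(=O)C=C1C | intermediate
11 | 5-bromo-2-methylpent-2-ene | CC(C)=CCCBr | starting material
12 | (4-methylpent-3-enyl)magnesium bromide | CC(C)=CCC[Mg]Br | intermediate
13 | trimethylsilyl enol ether (C9=C1) of 14 | CC(C)=CCC/C(C)=C/C[C@@H]1CCC(O[Si](C)(C)C)=C[C@@]1(C)CCC=C(C)C | intermediate
14 | (3R,4S)-4-geranyl-3-methyl-3-homoprenylcyclohexan-1-one (homoprenyl trans, methyl cis to geranyl) | CC(C)=CCC/C(C)=C/C[C@@H]1CCC(=O)C[C@@]1(C)CCC=C(C)C | intermediate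
15 | prenyl bromide | CC(C)=CCBr | starting material
16 | kinetic lithium enolate of 14 (C9=C5) | CC(C)=CCC/C(C)=C/C[C@@H]1CC=C(O[Li])C[C@@]1(C)CCC=C(C)C | intermediate
17 | C5-prenyl ketone: 6-prenyl derivative of 14, C5 epimer mixture | CC(C)=CCC/C(C)=C/C[C@@H]1CC(CC=C(C)C)C(=O)C[C@@]1(C)CCC=C(C)C | intermediate
18 | tetrasubstituted trimethylsilyl enol ether (C9=C5) of 17 | CC(C)=CCC/C(C)=C/C[C@@H]1CC(CC=C(C)C)=C(O[Si](C)(C)C)C[C@@]1(C)CCC=C(C)C | intermediate
19 | 3-(trimethylsilyl)propynal | C[Si](C)(C)C#CC=O | starting material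
20 | lithium enolate (C9=C5) from 18 | CC(C)=CCC/C(C)=C/C[C@@H]1CC(CC=C(C)C)=C(O[Li])C[C@@]1(C)CCC=C(C)C | intermediate
21 | lithium aldolate: C5 carries prenyl (cis to geranyl) and CH(OLi)C≡CSiMe3 (trans to geranyl), carbinol epimers | CC(C)=CCC/C(C)=C/C[C@@H]1C[C@@](CC=C(C)C)(C(O[Li])C#C[Si](C)(C)C)C(=O)C[C@@]1(C)CCC=C(C)C | intermediate
22 | triethylsilyl ether of the C5 aldol (C5: prenyl cis, CH(OSiEt3)C≡CSiMe3 trans to geranyl) | CC(C)=CCC/C(C)=C/C[C@@H]1C[C@@](CC=C(C)C)(C(O[Si](CC)(CC)CC)C#C[Si](C)(C)C)C(=O)C[C@@]1(C)CCC=C(C)C | intermediate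
23 | lithium enolate (C9=C1) of 22 | CC(C)=CCC/C(C)=C/C[C@@H]1C[C@@](CC=C(C)C)(C(O[Si](CC)(CC)CC)C#C[Si](C)(C)C)C(O[Li])=C[C@@]1(C)CCC=C(C)C | intermediate
24 | C1-prenyl derivative of 22 (C1 epimers) | CC(C)=CCC/C(C)=C/C[C@@H]1C[C@@](CC=C(C)C)(C(O[Si](CC)(CC)CC)C#C[Si](C)(C)C)C(=O)C(CC=C(C)C)[C@@]1(C)CCC=C(C)C | intermediate
25 | β-hydroxy ketone: C5 carries prenyl and CH(OH)C≡CH (C1 and carbinol epimers) | CC(C)=CCC/C(C)=C/C[C@@H]1C[C@@](CC=C(C)C)(C(O)C#C)C(=O)C(CC=C(C)C)[C@@]1(C)CCC=C(C)C | intermediate
26 | 2,6-diprenyl-6-propynoyl ring A ketone (propynoyl trans to geranyl; C1 epimers) | CC(C)=CCC/C(C)=C/C[C@@H]1C[C@@](CC=C(C)C)(C(=O)C#C)C(=O)C(CC=C(C)C)[C@@]1(C)CCC=C(C)C | intermediate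
27 | C9 tert-butyldimethylsilyl enol ether (C9=C1) of 26 | CC(C)=CCC/C(C)=C/C[C@@H]1C[C@@](CC=C(C)C)(C(=O)C#C)C(O[Si](C)(C)C(C)(C)C)=C(CC=C(C)C)[C@@]1(C)CCC=C(C)C | intermediate
28 | 1,5-diprenyl-7-geranyl-8-methyl-8-homoprenylbicyclo[3.3.1]non-2-ene-4,9-dione (geranyl exo, C8 methyl axial) | CC(C)=CCC/C(C)=C/C[C@@H]1C[C@]2(CC=C(C)C)C(=O)[C@@](CC=C(C)C)(C=CC2=O)[C@@]1(C)CCC=C(C)C | intermediate
29 | 3-hydroxybenzaldehyde | O=Cc1cccc(O)c1 | starting material
30 | 3-(tert-butyldimethylsilyloxy)benzaldehyde | CC(C)(C)[Si](C)(C)Oc1cccc(C=O)c1 | intermediate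
31 | (E)-3-(tert-butyldimethylsilyloxy)benzaldehyde oxime | CC(C)(C)[Si](C)(C)Oc1cccc(/C=N/O)c1 | intermediate
32 | N-hydroxy-3-(tert-butyldimethylsilyloxy)benzimidoyl chloride | CC(C)(C)[Si](C)(C)Oc1cccc(C(Cl)=NO)c1 | intermediate
33 | 3-(tert-butyldimethylsilyloxy)benzonitrile oxide | CC(C)(C)[Si](C)(C)Oc1cccc(C#[N+][O-])c1 | intermediate
34 | isoxazoline cis-fused at C2–C3 on the face away from the C6–C7–C8 bridge (O on C2, aryl-bearing carbon on C3) | CC(C)=CCC/C(C)=C/C[C@@H]1C[C@]2(CC=C(C)C)C(=O)[C@@](CC=C(C)C)([C@H]3ON=C(c4cccc(O[Si](C)(C)C(C)(C)C)c4)[C@H]3C2=O)[C@@]1(C)CCC=C(C)C | intermediate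
35 | isoxazole fused at C2–C3 (O on C2, 3-silyloxyphenyl on the carbon bonded to C3) | CC(C)=CCC/C(C)=C/C[C@@H]1C[C@]2(CC=C(C)C)C(=O)[C@@](CC=C(C)C)(c3onc(-c4cccc(O[Si](C)(C)C(C)(C)C)c4)c3C2=O)[C@@]1(C)CCC=C(C)C | intermediate
36 | enaminone: 3-[amino(3-silyloxyphenyl)methylidene]-2,4,9-trione (either alkene geometry) | CC(C)=CCC/C(C)=C/C[C@@H]1C[C@]2(CC=C(C)C)C(=O)[C@@](CC=C(C)C)(C(=O)C(=C(N)c3cccc(O[Si](C)(C)C(C)(C)C)c3)C2=O)[C@@]1(C)CCC=C(C)C | intermediate
37 | CNP0285073.1 | CC(C)=CCC/C(C)=C/C[C@@H]1C[C@]2(CC=C(C)C)C(=O)[C@@](CC=C(C)C)(C(=O)C(C(=O)c3cccc(O)c3)=C2O)[C@@]1(C)CCC=C(C)C | target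

**Step count**

Total: 19 steps (16 in the main line, 3 for the aryl fragment). Longest linear sequence: 16 steps (steps 1–13 and 17–19).

**Steps most likely to fail**

1. Step 13. Bond formation between the fully substituted C1 and the alkyne terminus may be too slow beside quaternary C8, so that hydrolysis of the silyl enol ether or cyclisation of the C5 prenyl alkene onto the gold-bound alkyne takes over. The fallback sets out from diketone 26 and comes back at enone 28. It uses neither the silyl enol ether nor gold: 26 is treated with a catalytic hindered base (t-BuOK in t-BuOH–THF, or Cs2CO3 in MeCN, rt to 40 °C), so that reversible enolisation at C1 is followed by intramolecular conjugate addition of the enolate to the ynone terminus (anionic 6-endo-dig Michael cyclisation). This gives 28 directly and makes no new compound.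

2. Step 17. Cycloaddition at the hindered C2=C3 bond may be slower than dimerisation of the nitrile oxide and its addition to the side-chain alkenes, or the dipole may add in the reversed orientation. The fallback sets out from enone 28 and comes back at isoxazole 35. Weitz–Scheffer epoxidation (t-BuOOH, DBU, CH2Cl2, rt) gives the 2,3-epoxy ketone F1. Isomerisation with zerovalent palladium (Pd(PPh3)4, 1,2-bis(diphenylphosphino)ethane, toluene, 100 °C) turns it into the bicyclic 2,4,9-trione F2. The enolate of F2 (Et3N, CH2Cl2) is C-acylated at C3 by nitrile oxide 33 released from 32, and acid-promoted cyclodehydration (TsOH, rt) of the oxime gives isoxazole 35 together with its regioisomer F3 (ring oxygen on C4). Both are opened in step 19 to the same enaminone 36.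

3. Step 12. Enolisation at the hindered C1–H may be slower than degradation of the terminal ynone by the silyl triflate and base (conjugate addition, oligomerisation). The fallback sets out from 24 and comes back at 27. Pyridinium p-toluenesulfonate in MeOH (0 °C) removes only the O-triethylsilyl group and gives the hydroxy ketone F4. Dess–Martin oxidation gives the C-silylated ynone F5, which has no acidic alkyne hydrogen and a shielded β-carbon. Hard enolisation (KN(SiMe3)2, THF, −78 °C, then t-BuMe2SiOTf) gives the silyl enol ether F6. Protodesilylation of the alkyne catalysed by AgNO3 (acetone–H2O, rt) then gives 27.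

**Further compounds**

F0 | step 13 | none | none
F1 | step 17 | 2,3-epoxide of 28 (epoxide on the face away from the C6–C7–C8 bridge) | CC(C)=CCC/C(C)=C/C[C@@H]1C[C@]2(CC=C(C)C)C(=O)[C@@](CC=C(C)C)([C@H]3O[C@H]3C2=O)[C@@]1(C)CCC=C(C)C
F2 | step 17 | 4-hydroxy-1,5-diprenyl-7-geranyl-8-methyl-8-homoprenylbicyclo[3.3.1]non-3-ene-2,9-dione (trione, enol form) | CC(C)=CCC/C(C)=C/C[C@@H]1C[C@]2(CC=C(C)C)C(=O)[C@@](CC=C(C)C)(C(=O)C=C2O)[C@@]1(C)CCC=C(C)C
F3 | step 17 | regioisomeric isoxazole fused at C3–C4 (ring oxygen on C4, C2 ketone) | CC(C)=CCC/C(C)=C/C[C@@H]1C[C@]2(CC=C(C)C)C(=O)[C@@](CC=C(C)C)(C(=O)c3c(-c4cccc(O[Si](C)(C)C(C)(C)C)c4)noc32)[C@@]1(C)CCC=C(C)C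
F4 | step 12 | hydroxy ketone: C5 carries prenyl and CH(OH)C≡CSiMe3 | CC(C)=CCC/C(C)=C/C[C@@H]1C[C@@](CC=C(C)C)(C(O)C#C[Si](C)(C)C)C(=O)C(CC=C(C)C)[C@@]1(C)CCC=C(C)C
F5 | step 12 | C-trimethylsilyl ynone diketone | CC(C)=CCC/C(C)=C/C[C@@H]1C[C@@](CC=C(C)C)(C(=O)C#C[Si](C)(C)C)C(=O)C(CC=C(C)C)[C@@]1(C)CCC=C(C)C
F6 | step 12 | C9 tert-butyldimethylsilyl enol ether of F5 | CC(C)=CCC/C(C)=C/C[C@@H]1C[C@@](CC=C(C)C)(C(=O)C#C[Si](C)(C)C)C(O[Si](C)(C)C(C)(C)C)=C(CC=C(C)C)[C@@]1(C)CCC=C(C)C
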